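## Retrosynthetic overview

1. The target is reached by mono-oxidation (allylic carbinol to enone) of the C2-symmetric (3S,6S,3'S,6'S)-ε,ε-carotene-3,3'-diol, so both end groups come from one building block.
2. The C40 diol is cut at C11=C12 and C11'=C12': a double Wittig reaction of two C15 3-hydroxy-ε phosphonium salts with the C10 trienedial.
3. The C15 salt comes from (3S,6S)-3-hydroxy-α-ionone (vinyl Grignard, allylic phosphonium formation), itself made from (S)-α-ionone by enzymatic C3 hydroxylation trans to the side chain (cyclise first, hydroxylate second, as in ε-ring biosynthesis).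
4. Ring formation is the only ring-forming step and serves both rings: a catalyst-controlled, proton-initiated cyclisation of acyclic pseudoionone (C1–C6 bond, loss of H-4) that sets C6 as S directly.

Assumption: the sense of induction of the chiral acid in step 1 must be found by experiment, the antipode that gives (S)-2 is the one written, and commercial (3E,5E)-rich pseudoionone is used.

## Route

Step 1
Reactants: 1 pseudoionone, (3E,5E)-6,10-dimethylundeca-3,5,9-trien-2-one
Product: 2 (S)-α-ionone, (3E)-4-[(1S)-2,6,6-trimethylcyclohex-2-en-1-yl]but-3-en-2-one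
Conditions: (S,S)-IDPi acid {[(S)-3,3'-Ar2-BINOL-O2]P(=NSO2CF3)}2NH, Ar = 3,5-(CF3)2C6H3 (5 mol %), (CF3)3COH/CH2Cl2, −20 → 0 °C
Reagents that add atoms: none
Why: Proposed new method: the confined strong acid protonates C2 of the terminal trisubstituted alkene of 1 held in a chair-like fold inside the chiral anion pocket (ketone hydrogen-bonded to the catalyst, 5E/5Z isomers of the protonated dienone interconverting), C6 of the dienone attacks C1 on the catalyst-selected π-face to set the C6 stereocentre, and the ion-paired anion removes H-4 from the tertiary C5 cation to give the ε-ring olefin under kinetic control; the closest known reaction types are the H3PO4-mediated cation–olefin cyclisation of pseudoionone to racemic α-ionone and IDPi-catalysed enantioselective proton-initiated polyene cyclisations in fluorinated alcohols.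

Step 2
Reactants: 2 (S)-α-ionone
Product: 3 (3S,6S)-3-hydroxy-α-ionone, (3E)-4-[(1S,4S)-4-hydroxy-2,6,6-trimethylcyclohex-2-en-1-yl]but-3-en-2-one
Conditions: engineered cytochrome P450 BM3 (CYP102A1) C3-hydroxylase variant (cell-free extract), air, NADP+ (cat.), D-glucose, glucose dehydrogenase, K2HPO4/KH2PO4 buffer pH 7.4, 2% DMSO, 25 °C
Reagents that add atoms: dioxygen, O=O
Why: Enzymatic allylic C–H hydroxylation (hydrogen abstraction/oxygen rebound at the haem) is known for α-ionone to occur at C3 on the ring face opposite the C6 side chain, so (6S)-2 gives the trans (3S,6S)-carbinol, as the ε-ring hydroxylase does in biosynthesis.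

Step 3
Reactants: 3 (3S,6S)-3-hydroxy-α-ionone
Product: 4 (1S,4S)-4-[(1E)-3-hydroxy-3-methylpenta-1,4-dien-1-yl]-3,5,5-trimethylcyclohex-2-en-1-ol (mixture of C9 epimers)
Conditions: CH2=CHMgBr (3 equiv), THF, −30 → 0 °C; then sat. aq. NH4Cl
Reagents that add atoms: vinylmagnesium bromide, C=C[Mg]Br
Why: Grignard 1,2-addition to the methyl enone (the first equivalent is consumed by the free hydroxyl) gives the C15 vinyl carbinol; the new C9 centre is an inconsequential mixture erased in step 4, and C3 and C6 are untouched at low temperature.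

Step 4
Reactants: 4 C15 vinyl carbinol diol
Product: 5 [(2E,4E)-5-[(1S,4S)-4-hydroxy-2,6,6-trimethylcyclohex-2-en-1-yl]-3-methylpenta-2,4-dien-1-yl]triphenylphosphonium bromide
Conditions: PPh3·HBr (1.05 equiv), MeOH, 0 °C → rt; recrystallise (CH2Cl2/EtOAc)
Reagents that add atoms: triphenylphosphine hydrobromide, [Br-].[PH+](c1ccccc1)(c1ccccc1)c1ccccc1
Why: Allylic transposition (SN1'-type): the doubly allylic tertiary carbinol ionises to a pentadienyl cation that PPh3 captures at the unhindered terminus to give the (2E,4E) salt, while the ring secondary allylic carbinol ionises far more slowly; crystallisation removes the 9Z isomer and raises the ee.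

Step 5
Reactants: 5 C15 phosphonium bromide (2.2 equiv); 6 (2E,4E,6E)-2,7-dimethylocta-2,4,6-trienedial (C10 dialdehyde)
Product: 9 (all-E)-(3S,6S,3'S,6'S)-ε,ε-carotene-3,3'-diol, via C15 ylide 7 (not isolated), via C25 hydroxy-apo-aldehyde 8 (not isolated)
Conditions: NaOMe (2.2 equiv), CH2Cl2/MeOH, 0 °C → rt; then heptane, reflux (Z → E); crystallise
Reagents that add atoms: none
Why: Double Wittig olefination (C15 + C10 + C15) with free hydroxyls tolerated; the Z isomers at the new C11=C12 and C11'=C12' bonds are isomerised thermally to all-E, no stereocentre is touched, and joining two enantioenriched halves leaves the minor enantiomer mainly in a separable meso-type diastereomer.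

Step 6
Reactants: 9 (all-E)-(3S,6S,3'S,6'S)-ε,ε-carotene-3,3'-diol
Product: 10 (all-E)-(6S,3'S,6'S)-3'-hydroxy-ε,ε-caroten-3-one (target, CNP0344065.1)
Conditions: activated MnO2 (excess), acetone, rt, dark, Ar, stopped at about half conversion; SiO2 chromatography, 9 recycled
Reagents that add atoms: none
Why: Chemoselective MnO2 oxidation of an allylic carbinol under neutral conditions; the two identical, remote carbinols react independently, so the mono-enone is the main product at half conversion, and C6, C6' and C3' are not affected.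

## Compound list

1 | pseudoionone, (3E,5E)-6,10-dimethylundeca-3,5,9-trien-2-one | CC(=O)/C=C/C=C(C)/CCC=C(C)C | starting material
2 | (S)-α-ionone, (3E)-4-[(1S)-2,6,6-trimethylcyclohex-2-en-1-yl]but-3-en-2-one | CC(=O)/C=C/[C@@H]1C(C)=CCCC1(C)C | intermediate
3 | (3S,6S)-3-hydroxy-α-ionone, (3E)-4-[(1S,4S)-4-hydroxy-2,6,6-trimethylcyclohex-2-en-1-yl]but-3-en-2-one | CC(=O)/C=C/[C@@H]1C(C)=C[C@@H](O)CC1(C)C | intermediate
4 | (1S,4S)-4-[(1E)-3-hydroxy-3-methylpenta-1,4-dien-1-yl]-3,5,5-trimethylcyclohex-2-en-1-ol (C9 epimers) | C=CC(C)(O)/C=C/[C@@H]1C(C)=C[C@@H](O)CC1(C)C | intermediate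
5 | [(2E,4E)-5-[(1S,4S)-4-hydroxy-2,6,6-trimethylcyclohex-2-en-1-yl]-3-methylpenta-2,4-dien-1-yl]triphenylphosphonium bromide | [Br-].c1ccccc1[P+](c1ccccc1)(c1ccccc1)C/C=C(C)/C=C/[C@@H]1C(C)=C[C@@H](O)CC1(C)C | intermediate
6 | (2E,4E,6E)-2,7-dimethylocta-2,4,6-trienedial | O=C/C(C)=C/C=C/C=C(C)/C=O | starting material
7 | C15 ylide, [(2E,4E)-5-[(1S,4S)-4-hydroxy-2,6,6-trimethylcyclohex-2-en-1-yl]-3-methylpenta-2,4-dien-1-ylidene]triphenylphosphorane | c1ccccc1P(c1ccccc1)(c1ccccc1)=C/C=C(C)/C=C/[C@@H]1C(C)=C[C@@H](O)CC1(C)C | intermediate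
8 | C25 hydroxy-apo-aldehyde, (2E,4E,6E,8E,10E,12E)-13-[(1S,4S)-4-hydroxy-2,6,6-trimethylcyclohex-2-en-1-yl]-2,7,11-trimethyltrideca-2,4,6,8,10,12-hexaenal | O=C/C(C)=C/C=C/C=C(C)/C=C/C=C(C)/C=C/[C@@H]1C(C)=C[C@@H](O)CC1(C)C | intermediate
9 | (all-E)-(3S,6S,3'S,6'S)-ε,ε-carotene-3,3'-diol | CC1=C[C@@H](O)CC(C)(C)[C@@H]1/C=C/C(C)=C/C=C/C(C)=C/C=C/C=C(C)/C=C/C=C(C)/C=C/[C@@H]1C(C)=C[C@@H](O)CC1(C)C | intermediate
10 | (all-E)-(6S,3'S,6'S)-3'-hydroxy-ε,ε-caroten-3-one | CC1=CC(=O)CC(C)(C)[C@@H]1/C=C/C(C)=C/C=C/C(C)=C/C=C/C=C(C)/C=C/C=C(C)/C=C/[C@@H]1C(C)=C[C@@H](O)CC1(C)C | target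

## Step count and risks

Total step count: 6. Longest linear sequence: 6 steps (1 → 2 → 3 → 4 → 5 → 9 → 10); compound 6 is purchased.

The three steps most likely to fail are steps 1, 4 and 6.

Step 1 is an untested catalytic asymmetric cyclisation; it may give low ee or mainly β- or γ-ionone. The fallback sets out from 1 and comes back at 3, replacing asymmetric catalysis by resolution after hydroxylation. Cyclisation of 1 in 85% H3PO4 gives racemic α-ionone F1. The hydroxylase of step 2 is trans-selective for both enantiomers, so it gives 3 together with its enantiomer (3R,6R)-3-hydroxy-α-ionone F2. Lipase-catalysed acylation (Burkholderia cepacia lipase, vinyl acetate, hexane/t-BuOMe) is expected to acylate the (3R)-carbinol preferentially, as it does with simpler cyclohex-2-enols. This gives (3R,6R)-3-acetoxy-α-ionone F3 and leaves 3, which is separated by chromatography and carried on.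

Step 4 exposes the ring allylic carbinol to HBr, which may cause substitution or dehydration in the ring. The fallback sets out from 3 and 6 and comes back at 9; it reverses the polarity of the coupling so that the ring carbinol never meets acid. Horner–Wadsworth–Emmons reaction of 3 with diethyl cyanomethylphosphonate (NaH, THF) gives the hydroxy nitrile F4. Reduction with i-Bu2AlH (toluene, −78 °C, mild aqueous work-up) gives the C15 hydroxy aldehyde F5. Separately, 6 is reduced (NaBH4, MeOH) to the C10 diol F6 and converted with PPh3·HBr into the C10 bis(triphenylphosphonium) dibromide F7. NaOMe turns F7 into the bis-ylide F8, which couples twice with F5 through the C25 hydroxy ylide F9 to give 9 after thermal Z → E isomerisation.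

Step 6 is statistical: it gives at best about half of the material as 10 per pass, beside recovered 9 and the dione. The fallback sets out from 5 and 6 and comes back at 10; the two ends are differentiated before the second coupling. Wittig reaction of 5 (NaOMe) with a threefold excess of 6 gives the mono-coupled aldehyde 8, now isolated. MnO2 oxidises its ring allylic carbinol (the conjugated aldehyde is inert) to the C25 keto-apo-aldehyde F10. A second Wittig reaction of F10 with ylide 7, generated from 5 in refluxing 1,2-epoxybutane, gives 10 directly. The epoxide acts as a neutral HBr scavenger, which protects the base-sensitive C6–H of the 3-oxo ring.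

## Further compounds

F1 | step 1 | racemic α-ionone, (3E)-4-(2,6,6-trimethylcyclohex-2-en-1-yl)but-3-en-2-one | CC(=O)/C=C/C1C(C)=CCCC1(C)C
F2 | step 1 | (3R,6R)-3-hydroxy-α-ionone | CC(=O)/C=C/[C@H]1C(C)=C[C@H](O)CC1(C)C
F3 | step 1 | (3R,6R)-3-acetoxy-α-ionone | CC(=O)/C=C/[C@H]1C(C)=C[C@H](OC(C)=O)CC1(C)C
F4 | step 4 | (2E,4E)-5-[(1S,4S)-4-hydroxy-2,6,6-trimethylcyclohex-2-en-1-yl]-3-methylpenta-2,4-dienenitrile | N#C/C=C(C)/C=C/[C@@H]1C(C)=C[C@@H](O)CC1(C)C
F5 | step 4 | (2E,4E)-5-[(1S,4S)-4-hydroxy-2,6,6-trimethylcyclohex-2-en-1-yl]-3-methylpenta-2,4-dienal | O=C/C=C(C)/C=C/[C@@H]1C(C)=C[C@@H](O)CC1(C)C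
F6 | step 4 | (2E,4E,6E)-2,7-dimethylocta-2,4,6-triene-1,8-diol | OC/C(C)=C/C=C/C=C(C)/CO
F7 | step 4 | [(2E,4E,6E)-2,7-dimethylocta-2,4,6-triene-1,8-diyl]bis(triphenylphosphonium) dibromide | [Br-].[Br-].c1ccccc1[P+](c1ccccc1)(c1ccccc1)C/C(C)=C/C=C/C=C(C)/C[P+](c1ccccc1)(c1ccccc1)c1ccccc1
F8 | step 4 | C10 bis-ylide, [(2E,4E,6E)-2,7-dimethylocta-2,4,6-triene-1,8-diylidene]bis(triphenylphosphorane) | c1ccccc1P(c1ccccc1)(c1ccccc1)=C/C(C)=C/C=C/C=C(C)/C=P(c1ccccc1)(c1ccccc1)c1ccccc1
F9 | step 4 | C25 hydroxy ylide, [(2E,4E,6E,8E,10E,12E)-13-[(1S,4S)-4-hydroxy-2,6,6-trimethylcyclohex-2-en-1-yl]-2,7,11-trimethyltrideca-2,4,6,8,10,12-hexaen-1-ylidene]triphenylphosphorane | c1ccccc1P(c1ccccc1)(c1ccccc1)=C/C(C)=C/C=C/C=C(C)/C=C/C=C(C)/C=C/[C@@H]1C(C)=C[C@@H](O)CC1(C)C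
F10 | step 6 | C25 keto-apo-aldehyde, (2E,4E,6E,8E,10E,12E)-2,7,11-trimethyl-13-[(1S)-2,6,6-trimethyl-4-oxocyclohex-2-en-1-yl]trideca-2,4,6,8,10,12-hexaenal | O=C/C(C)=C/C=C/C=C(C)/C=C/C=C(C)/C=C/[C@@H]1C(C)=CC(=O)CC1(C)C
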